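The pyrrole is disconnected at N1–C5 and at the carbon–carbon bond C2–C3. The ring allows this because N1, C2 and the formyl carbon on C2 are the nitrogen, α-carbon and carboxyl carbon of glycine, whereas C3, C4, C5 and the nonadecyl chain on C5 are a β-alkyl enal. One base-mediated operation unites ethyl N-tosylglycinate with (E)-docos-2-enal: the sulfonamide nitrogen adds in conjugate fashion, then the glycinate α-carbon closes onto the aldehyde, giving a 3-hydroxy-1-tosylpyrrolidine-2-carboxylate that holds all 24 carbons of the target. Dehydration and loss of sulfinate aromatise the ring, so no oxidant is needed, and the ester is adjusted to the aldehyde.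

Key step: step 4

Assumption: the alkyl group is read as unbranched nonadecyl (19 carbons), so the target is 5-nonadecyl-1H-pyrrole-2-carbaldehyde, C24H43NO, with no stereocentre; ring atoms are numbered N1, C2 (bearing CHO), C3, C4, C5 (bearing the chain).

Step 1
Reactants: 1 1-icosanol
Product: 2 icosanal
Conditions: 2,2,6,6-tetramethylpiperidin-1-oxyl (TEMPO, 0.1 equiv), PhI(OAc)2 (1.1 equiv), CH2Cl2, rt
Reagents that add atoms: none
Why: Oxoammonium-mediated alcohol oxidation (TEMPO/PhI(OAc)2) stops at the aldehyde in the absence of water and runs at room temperature, where the waxy C20 alcohol stays dissolved.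

Step 2
Reactants: 2 icosanal; 3 (triphenylphosphoranylidene)acetaldehyde
Product: 4 (E)-docos-2-enal
Conditions: 3 (1.1 equiv), toluene, 80 °C
Reagents that add atoms: none
Why: Wittig olefination with a carbonyl-stabilised ylide should give the E-enal; the ylide attacks the saturated aldehyde faster than the conjugated product, and its small excess restrains a second chain extension.

Step 3
Reactants: 5 glycine ethyl ester hydrochloride; 6 p-toluenesulfonyl chloride
Product: 7 ethyl N-tosylglycinate
Conditions: Et3N (2.2 equiv), CH2Cl2, 0 °C → rt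
Reagents that add atoms: none
Why: N-Sulfonylation of a primary amine by a sulfonyl chloride (Hinsberg-type); Et3N frees the amine from its salt and takes up the HCl, and the ester is untouched.

Step 4
Reactants: 4 (E)-docos-2-enal; 7 ethyl N-tosylglycinate
Product: 9 ethyl 3-hydroxy-5-nonadecyl-1-tosylpyrrolidine-2-carboxylate (diastereomer mixture), via ethyl N-(1-oxodocosan-3-yl)-N-tosylglycinate 8 (not isolated)
Conditions: 1,8-diazabicyclo[5.4.0]undec-7-ene (DBU, 2.2 equiv), THF, 0 °C → rt; 4 (1.1 equiv) added dropwise to 7 and DBU
Reagents that add atoms: none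
Why: DBU deprotonates the sulfonamide N–H of 7, which is far more acidic than the α-C–H, and the soft nitrogen anion adds reversibly to C3 of enal 4 to form N1–C5 in adduct 8; in 8 the glycinate CH2 lies between the ester and a fully substituted sulfonamide nitrogen, so DBU now generates the ester enolate, which attacks the aldehyde carbon and forms C2–C3. This is the opening stage of the Kenner pyrrole synthesis in its DBU variant, an aza-Michael/intramolecular aldol cascade of N-sulfonyl glycinates with α,β-unsaturated carbonyl compounds. The pyrrolidine ring closes by a 5-(enolexo)-exo-trig aldol, a geometrically favoured mode. The three new stereocentres (C2, C3, C5) form under reversible conditions without control, and a diastereomer mixture is expected; no control is needed because all three carbons become sp2 in steps 5 and 6. The step needs conjugate addition before carbonyl addition and cross-reaction before enal self-condensation. The first is secured by the acidity order N–H over C–H in 7 and by the fact that only the 1,4-adduct can close a five-membered ring; the second by keeping free enal dilute through slow addition.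

Step 5
Reactants: 9 ethyl 3-hydroxy-5-nonadecyl-1-tosylpyrrolidine-2-carboxylate
Product: 11 ethyl 5-nonadecyl-1-tosyl-2,5-dihydro-1H-pyrrole-2-carboxylate (diastereomer mixture), via 3-O-dichlorophosphate ester 10 (not isolated)
Conditions: POCl3 (3 equiv), pyridine, 0 °C → rt; ice/aq. HCl work-up
Reagents that add atoms: none
Why: The secondary hydroxyl is activated as its dichlorophosphate and pyridine removes a C4 proton in an E2 dehydration (POCl3–pyridine dehydration, second stage of the Kenner sequence); any C2=C3 isomer would reach the same pyrrole in step 6 through the common dienolate.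

Step 6
Reactants: 11 ethyl 5-nonadecyl-1-tosyl-2,5-dihydro-1H-pyrrole-2-carboxylate
Product: 13 ethyl 5-nonadecyl-1H-pyrrole-2-carboxylate, via ethyl 2-nonadecyl-2H-pyrrole-5-carboxylate 12 (not isolated)
Conditions: DBU (2.5 equiv), THF, rt → 60 °C
Reagents that add atoms: none
Why: DBU removes the C2–H (α to the ester and allylic), the dienolate expels p-toluenesulfinate from nitrogen in an E1cB 1,2-elimination, and the 2H-pyrrole tautomerises to the aromatic 1H-pyrrole (final stage of the Kenner pyrrole synthesis).

Step 7
Reactants: 13 ethyl 5-nonadecyl-1H-pyrrole-2-carboxylate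
Product: 14 (5-nonadecyl-1H-pyrrol-2-yl)methanol
Conditions: LiAlH4 (2.5 equiv), THF, 0 °C; then H2O, aq. NaOH (Fieser work-up); crude 14 taken on at once
Reagents that add atoms: none
Why: Hydride reduction of an ester to the primary alcohol; the N–H consumes one hydride first, and holding the mixture at 0 °C with a basic work-up should stop at the carbinol, because loss of aluminate to an azafulvene (the path to the 2-methylpyrrole) needs higher temperature.

Step 8
Reactants: 14 (5-nonadecyl-1H-pyrrol-2-yl)methanol
Product: 15 5-nonadecyl-1H-pyrrole-2-carbaldehyde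
Conditions: activated MnO2 (15 equiv), CH2Cl2, rt
Reagents that add atoms: none
Why: MnO2 oxidation of a benzylic-type (pyrrolylmethyl) alcohol gives the aldehyde under neutral heterogeneous conditions that leave the electron-rich ring and the N–H untouched.

Compound list
1 | 1-icosanol | CCCCCCCCCCCCCCCCCCCCO | starting material
2 | icosanal | CCCCCCCCCCCCCCCCCCCC=O | intermediate
3 | (triphenylphosphoranylidene)acetaldehyde | O=CC=P(c1ccccc1)(c1ccccc1)c1ccccc1 | starting material
4 | (E)-docos-2-enal | CCCCCCCCCCCCCCCCCCC/C=C/C=O | intermediate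
5 | glycine ethyl ester hydrochloride | CCOC(=O)CN.Cl | starting material
6 | p-toluenesulfonyl chloride | Cc1ccc(cc1)S(=O)(=O)Cl | starting material
7 | ethyl N-tosylglycinate | CCOC(=O)CNS(=O)(=O)c1ccc(C)cc1 | intermediate
8 | ethyl N-(1-oxodocosan-3-yl)-N-tosylglycinate (racemic) | CCCCCCCCCCCCCCCCCCCC(CC=O)N(CC(=O)OCC)S(=O)(=O)c1ccc(C)cc1 | intermediate (not isolated)
9 | ethyl 3-hydroxy-5-nonadecyl-1-tosylpyrrolidine-2-carboxylate (diastereomer mixture) | CCCCCCCCCCCCCCCCCCCC1CC(O)C(C(=O)OCC)N1S(=O)(=O)c2ccc(C)cc2 | intermediate
10 | ethyl 3-(dichlorophosphoryloxy)-5-nonadecyl-1-tosylpyrrolidine-2-carboxylate (diastereomer mixture) | CCCCCCCCCCCCCCCCCCCC1CC(OP(=O)(Cl)Cl)C(C(=O)OCC)N1S(=O)(=O)c2ccc(C)cc2 | intermediate (not isolated)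
11 | ethyl 5-nonadecyl-1-tosyl-2,5-dihydro-1H-pyrrole-2-carboxylate (diastereomer mixture) | CCCCCCCCCCCCCCCCCCCC1C=CC(C(=O)OCC)N1S(=O)(=O)c2ccc(C)cc2 | intermediate
12 | ethyl 2-nonadecyl-2H-pyrrole-5-carboxylate (racemic) | CCCCCCCCCCCCCCCCCCCC1C=CC(C(=O)OCC)=N1 | intermediate (not isolated)
13 | ethyl 5-nonadecyl-1H-pyrrole-2-carboxylate | CCCCCCCCCCCCCCCCCCCc1ccc(C(=O)OCC)[nH]1 | intermediate
14 | (5-nonadecyl-1H-pyrrol-2-yl)methanol | CCCCCCCCCCCCCCCCCCCc1ccc(CO)[nH]1 | intermediate
15 | 5-nonadecyl-1H-pyrrole-2-carbaldehyde | CCCCCCCCCCCCCCCCCCCc1ccc(C=O)[nH]1 | target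

Total step count: 8
Longest linear sequence: 7 steps (steps 1, 2, 4, 5, 6, 7, 8); step 3 is a one-step branch.

Steps most likely to fail

Step 4 (key step). DBU may enolise the enal at its γ-position and drive self-condensation faster than the aza-Michael addition, or the reversible conjugate addition may revert before the aldol closure sets in. The fallback builds the ring by Paal–Knorr condensation instead; it sets out from icosanal 2 and comes back to the route at the target 15. Addition of [2-(1,3-dioxolan-2-yl)ethyl]magnesium bromide to 2 in THF at 0 °C should give 1-(1,3-dioxolan-2-yl)docosan-3-ol F1. Dess–Martin periodinane in CH2Cl2 (NaHCO3) should oxidise it to 1-(1,3-dioxolan-2-yl)docosan-3-one F2. Aqueous HCl in THF unmasks 4-oxotricosanal F3, which is condensed without isolation with NH4OAc in AcOH to 2-nonadecyl-1H-pyrrole F4. Vilsmeier–Haack formylation (POCl3, DMF, 1,2-dichloroethane, 0 °C → rt) attacks the free α-position; hydrolysis of [(5-nonadecyl-1H-pyrrol-2-yl)methylidene]dimethyliminium chloride F5 with aqueous NaOAc gives 15.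

Step 7. Over-reduction may occur, in which the N-metalated carbinol loses aluminate to an azafulvene that takes up a further hydride, or the carbinol may self-condense under traces of acid during isolation. The fallback adjusts the oxidation level before the ring becomes aromatic; it sets out from pyrroline 11 and comes back at 15. i-Bu2AlH (DIBAL-H, CH2Cl2, −78 → 0 °C) should reduce the ester of 11 to (5-nonadecyl-1-tosyl-2,5-dihydro-1H-pyrrol-2-yl)methanol F6, an ordinary N-sulfonyl amino alcohol in which the nitrogen lone pair is tied up and no azafulvene can form. Dess–Martin periodinane (CH2Cl2, NaHCO3) should give 5-nonadecyl-1-tosyl-2,5-dihydro-1H-pyrrole-2-carbaldehyde F7. DBU in THF then removes the C2–H, now acidified by the aldehyde, expels sulfinate and delivers 15 after tautomerisation.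

Step 2. A second olefination of the product enal (vinylogous chain extension) may compete, and conversion may be slow at the temperature that the weakly nucleophilic ylide requires, giving icosanal time to self-condense. The fallback uses ester olefination and redox adjustment; it sets out from 2 and comes back at 4. Horner–Wadsworth–Emmons reaction of 2 with triethyl phosphonoacetate (NaH, THF, 0 °C → rt) should give ethyl (E)-docos-2-enoate F8. i-Bu2AlH (toluene/CH2Cl2, −40 → 0 °C) reduces it to (E)-docos-2-en-1-ol F9, and MnO2 in CH2Cl2 at rt oxidises the allylic alcohol to 4.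

Further compounds
F1 | step 4 | 1-(1,3-dioxolan-2-yl)docosan-3-ol (racemic) | CCCCCCCCCCCCCCCCCCCC(O)CCC1OCCO1
F2 | step 4 | 1-(1,3-dioxolan-2-yl)docosan-3-one | CCCCCCCCCCCCCCCCCCCC(=O)CCC1OCCO1
F3 | step 4 | 4-oxotricosanal | CCCCCCCCCCCCCCCCCCCC(=O)CCC=O
F4 | step 4 | 2-nonadecyl-1H-pyrrole | CCCCCCCCCCCCCCCCCCCc1ccc[nH]1
F5 | step 4 | [(5-nonadecyl-1H-pyrrol-2-yl)methylidene]dimethyliminium chloride | CCCCCCCCCCCCCCCCCCCc1ccc(C=[N+](C)C)[nH]1.[Cl-]
F6 | step 7 | (5-nonadecyl-1-tosyl-2,5-dihydro-1H-pyrrol-2-yl)methanol (diastereomer mixture) | CCCCCCCCCCCCCCCCCCCC1C=CC(CO)N1S(=O)(=O)c2ccc(C)cc2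
F7 | step 7 | 5-nonadecyl-1-tosyl-2,5-dihydro-1H-pyrrole-2-carbaldehyde (diastereomer mixture) | CCCCCCCCCCCCCCCCCCCC1C=CC(C=O)N1S(=O)(=O)c2ccc(C)cc2
F8 | step 2 | ethyl (E)-docos-2-enoate | CCCCCCCCCCCCCCCCCCC/C=C/C(=O)OCC
F9 | step 2 | (E)-docos-2-en-1-ol | CCCCCCCCCCCCCCCCCCC/C=C/CO
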